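A direct plan would take the upper unit from the chiral pool as benzyl-protected leucorobinetinidin A1 and arylate its C4 cation with 3,4,5-tris(benzyloxy)phenol A2 to the 4α-arylflavan phenol A3.
It would then exchange the phenol OH of A3 for a formyl group in two steps (sulfonylation, carbonylation) to aldehyde A4, extend A4 by an aldol condensation to chalcone A5, reduce the enone, close the lower pyran ring under a chiral acid to flav-3-ene A6, and end with cis-dihydroxylation and hydrogenolysis.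
Weak step 1, the closure of the lower pyran ring to A6: the lower C2 would be set late, on the most advanced intermediate, by a ring closure without close precedent, and the 2H-chromene formed can lose C2 again by ring opening.
Weak step 2, the exchange of OH for CHO on A3: a sulfonylation and a carbonylation at the most crowded ring position, two functional-group steps that add one carbon.
Weak step 3, the linear rebuild of the lower C15 unit on the precious upper unit (seven steps from A3), although this unit exists complete, with C2 and C3 in the right configuration, in the chiral pool.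

Retrosynthetic overview
Feature used: the upper C4 is bonded to ring A ortho to O1 (para to O7) and to C2' of the central pyrogallol ring E (ring B of the lower unit), so ring A with C4 is an o-quinone methide and the upper pyran ring C is cut at C3–C4 and O1–C2.
Key disconnection: a chiral-acid-catalysed annulation of this o-quinone methide with an enamide that brings C2, C3 and ring B closes ring C as a 4H-chromene and sets C4; hydroboration of its C2=C3 enol ether then sets C2 and C3 from C4.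
The lower unit (rings D, F, E) comes complete from (+)-dihydrorobinetin (C2, C3 from the pool, C4 by a bulky hydride) and is joined as a 2'-aryllithium to 4-(benzyloxy)-2-hydroxybenzaldehyde, which supplies ring A and C4.
Ring order: ring F is closed from the start and ring C closes last; no flav-3-ene closure, no OH-to-CHO exchange and no rebuild of the lower unit are needed.
Key step: step 8

Assumption: (+)-dihydrorobinetin is available as the (2R,3R) enantiomer; rings are called A, C, B in the upper unit and D, F, E in the lower unit (E is the central ring, C1' on the lower C2, C2' on the upper C4); the (R)-acid of step 8 is taken to give (4S) as with simple o-hydroxybenzhydrols, and its enantiomer would be used if the sense on 10 were the opposite.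

Step 1
Reactants: 1 (+)-dihydrorobinetin
Product: 2 7,3',4',5'-tetra-O-benzyl-dihydrorobinetin
Conditions: BnBr (4.4 equiv), K2CO3, DMF, rt, Ar
Reagents that add atoms: benzyl bromide BrCc1ccccc1
Why: Williamson etherification of the four phenols with a carbonate base, which should leave the 3-OH and the C2/C3 stereocentres of the trans-dihydroflavonol untouched.

Step 2
Reactants: 2 7,3',4',5'-tetra-O-benzyl-dihydrorobinetin
Product: 3 (2R,3R)-7-(benzyloxy)-3-[(tert-butyldimethylsilyl)oxy]-2-[3,4,5-tris(benzyloxy)phenyl]chroman-4-one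
Conditions: TBSOTf, 2,6-lutidine, CH2Cl2, −78 to 0 °C
Reagents that add atoms: tert-butyldimethylsilyl trifluoromethanesulfonate CC(C)(C)[Si](C)(C)OS(=O)(=O)C(F)(F)F
Why: O-Silylation of the α-ketol gives a bulky equatorial 3-silyloxy group that shields the ketol from oxidation in step 3, directs the hydride in step 4 and cannot act as an internal nucleophile in step 8.

Step 3
Reactants: 3 (2R,3R)-7-(benzyloxy)-3-[(tert-butyldimethylsilyl)oxy]-2-[3,4,5-tris(benzyloxy)phenyl]chroman-4-one
Product: 4 (2R,3R)-7-(benzyloxy)-2-[2-bromo-3,4,5-tris(benzyloxy)phenyl]-3-[(tert-butyldimethylsilyl)oxy]chroman-4-one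
Conditions: NBS (1.05 equiv), MeCN, 0 °C, dark
Reagents that add atoms: N-bromosuccinimide O=C1CCC(=O)N1Br
Why: Electrophilic aromatic bromination should go to C2' (= C6') of ring E, ortho and para to benzyloxy groups, because ring D is deactivated by the C4 carbonyl group.

Step 4
Reactants: 4 (2R,3R)-7-(benzyloxy)-2-[2-bromo-3,4,5-tris(benzyloxy)phenyl]-3-[(tert-butyldimethylsilyl)oxy]chroman-4-one
Product: 6 (2R,3R,4S)-7-(benzyloxy)-2-[2-bromo-3,4,5-tris(benzyloxy)phenyl]-3,4-bis[(tert-butyldimethylsilyl)oxy]chroman (2,3-trans-3,4-cis), via lithium alkoxide 5 (not isolated)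
Conditions: LiBH(s-Bu)3 (1.1 equiv), THF, −78 °C; then TBSOTf (1.5 equiv), −78 to 0 °C (one pot)
Reagents that add atoms: lithium tri-sec-butylborohydride [Li+].CCC(C)[BH-](C(C)CC)C(C)CC (the lithium of 5); tert-butyldimethylsilyl trifluoromethanesulfonate CC(C)(C)[Si](C)(C)OS(=O)(=O)C(F)(F)F
Why: Reduction of a 2-substituted cyclic aryl ketone by a bulky trialkylborohydride, which should attack along the equatorial direction (as with 2-substituted 1-tetralones and 3-substituted chroman-4-ones) and give the axial 4-alkoxide cis to the 3-silyloxy group (C4 S), trapped in the same flask as its silyl ether.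

Step 5
Reactants: 6 (2R,3R,4S)-7-(benzyloxy)-2-[2-bromo-3,4,5-tris(benzyloxy)phenyl]-3,4-bis[(tert-butyldimethylsilyl)oxy]chroman; 7 4-(benzyloxy)-2-hydroxybenzaldehyde
Product: 10 [4-(benzyloxy)-2-hydroxyphenyl]{2,3,4-tris(benzyloxy)-6-[(2R,3R,4S)-7-(benzyloxy)-3,4-bis[(tert-butyldimethylsilyl)oxy]chroman-2-yl]phenyl}methanol (both carbinol epimers), via sodium phenolate 8 (not isolated), via aryllithium 9 (not isolated)
Conditions: 7, NaH, THF, 0 °C (gives 8); 6, t-BuLi (2.1 equiv), THF, −78 °C (gives 9); 8 added to 9, −78 to −20 °C; H2O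
Reagents that add atoms: sodium hydride [Na+].[H-] (the sodium of 8); tert-butyllithium [Li]C(C)(C)C (the lithium of 9)
Why: Bromine–lithium exchange and 1,2-addition of the aryllithium to the aldehyde join C2' of ring E to the future upper C4 and bring in ring A with its free ortho hydroxyl group; the carbinol configuration is of no consequence because step 8 erases it.

Step 6
Reactants: 11 3,4,5-tris(benzyloxy)benzaldehyde
Product: 12 3,4,5-tris(benzyloxy)benzonitrile
Conditions: I2, aq NH3, THF, rt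
Reagents that add atoms: ammonia N
Why: Oxidative conversion of an aldehyde into a nitrile through the aldimine and its N-iodo derivative, which loses HI.

Step 7
Reactants: 12 3,4,5-tris(benzyloxy)benzonitrile
Product: 14 N-{1-[3,4,5-tris(benzyloxy)phenyl]ethenyl}acetamide, via magnesium ketiminate 13 (not isolated)
Conditions: MeMgBr, THF, 0 to 50 °C; then Ac2O, 0 °C to rt
Reagents that add atoms: methylmagnesium bromide C[Mg]Br; acetic anhydride CC(=O)OC(C)=O
Why: Grignard addition to the nitrile stops at the N-magnesio ketimine, whose N-acetylation and imine–enamine tautomerisation give the N-acetyl enamide (one-pot enamide synthesis from nitriles).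

Step 8
Reactants: 10 [4-(benzyloxy)-2-hydroxyphenyl]{2,3,4-tris(benzyloxy)-6-[(2R,3R,4S)-7-(benzyloxy)-3,4-bis[(tert-butyldimethylsilyl)oxy]chroman-2-yl]phenyl}methanol; 14 N-{1-[3,4,5-tris(benzyloxy)phenyl]ethenyl}acetamide
Product: 17 (4S)-7-(benzyloxy)-2-[3,4,5-tris(benzyloxy)phenyl]-4-aryl-4H-chromene (aryl = ring E carrying the silylated lower unit), via o-quinone methide 15 (not isolated), via 2-acetamidochroman 16 (not isolated)
Conditions: (R)-3,3'-bis(2,4,6-triisopropylphenyl)-1,1'-binaphthyl-2,2'-diyl hydrogen phosphate (10 mol %), 14 (2 equiv), 4 Å MS, CHCl3, −20 °C, slow addition of 10; then pyridinium p-toluenesulfonate (0.2 equiv), 40 °C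
Reagents that add atoms: none
Why: The phosphoric acid dehydrates either carbinol epimer of 10 to the hydrogen-bonded (E)-o-quinone methide 15, the β-carbon of enamide 14 (held on the same phosphate through its N–H) adds to the methide carbon to form C3–C4, the phenol oxygen closes on the N-acyliminium carbon to form O1–C2 and give N,O-ketal 16, and the weak pyridinium acid then removes acetamide to leave the C2=C3 enol ether of 17. The closest known reaction type is the chiral phosphoric acid-catalysed conjugate addition–cyclisation of enamides and β-dicarbonyl compounds to o-quinone methides formed in situ from o-hydroxybenzhydrols, which gives 2-amidochromans and 4-aryl-4H-chromenes. One ring closes, the upper pyran ring C, as a stepwise formal [4+2] annulation of the oxadiene O1=C8a–C4a=C4 with the enamide C=C, the C–O bond forming by 6-exo-trig attack of the phenol oxygen on the iminium carbon. The only lasting new stereocentre, C4 (S), is set by the catalyst, which binds the planar methide and the enamide in one hydrogen-bonded ion-pair assembly and leaves one face of the methide carbon open; the aminal carbon C2 is lost again. The step needs the enamide to outrun all other nucleophiles and the acid to spare the lower unit: the enamide is by far the strongest π-nucleophile present and is used in excess while 10 is added slowly, O3 and O4 of ring F are bulky silyl ethers that cannot close the six-membered isochroman onto C4, ring D cannot reach C4 because ring F holds its free position next to O1 anti to the lower C2, and the weak acid should not ionise the silylated benzylic C4 of ring F.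

Step 9
Reactants: 17 (4S)-7-(benzyloxy)-2-[3,4,5-tris(benzyloxy)phenyl]-4-aryl-4H-chromene
Product: 19 (2R,3S,4S)-7-(benzyloxy)-2-[3,4,5-tris(benzyloxy)phenyl]-4-aryl-chroman-3-ol (2,3-trans-3,4-trans; aryl as in 17), via alkylborane 18 (not isolated)
Conditions: BH3·THF, THF, 0 °C to rt; then NaOH, H2O2, 0 °C
Reagents that add atoms: borane–tetrahydrofuran [BH3-][O+]1CCCC1 (the boron of 18); hydrogen peroxide OO
Why: Hydroboration–oxidation of a cyclic enol ether (as with 4H-flav-2-enes), in which boron adds to C3 (β to O1 and to the aryl group) and hydrogen to C2, both from the face opposite the C4 aryl group, so that C3 (S) is set trans to C4 and C2 (R) trans to C3, and the C–B bond is oxidised with retention.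

Step 10
Reactants: 19 (2R,3S,4S)-7-(benzyloxy)-2-[3,4,5-tris(benzyloxy)phenyl]-4-aryl-chroman-3-ol
Product: 20 octa-O-benzyl ether of the target (upper unit 2R,3S,4S; lower unit 2R,3S,4S with free 3,4-cis-diol)
Conditions: Bu4NF, THF, 0 °C to rt
Reagents that add atoms: none
Why: Fluoride-induced desilylation removes the two secondary silyl ethers of ring F while all phenols are still benzyl ethers, so that no phenoxide or quinone methide chemistry can touch the benzylic 4-OH.

Step 11
Reactants: 20 octa-O-benzyl ether of the target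
Product: 21 target, robinetinidol-(4α→2')-(2R,3S,4S)-leucorobinetinidin
Conditions: H2 (1 atm), Pd(OH)2/C, THF–MeOH, rt, neutral, stopped at complete debenzylation; filtration under Ar
Reagents that add atoms: none
Why: Catalytic hydrogenolysis of the eight aryl benzyl ethers under neutral conditions, in which the cyclic benzylic ether bonds and the secondary benzylic 4-OH of ring F should persist as in debenzylations of p-hydroxyphenyl carbinols, so that no stereocentre is touched.

Compound list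
1 | (+)-dihydrorobinetin, (2R,3R)-3,7-dihydroxy-2-(3,4,5-trihydroxyphenyl)chroman-4-one | Oc1ccc2c(c1)O[C@H](c1cc(O)c(O)c(O)c1)[C@@H](O)C2=O | starting material
2 | 7,3',4',5'-tetra-O-benzyl-dihydrorobinetin, (2R,3R)-7-(benzyloxy)-3-hydroxy-2-[3,4,5-tris(benzyloxy)phenyl]chroman-4-one | c1ccccc1COc1ccc2c(c1)O[C@H](c1cc(OCc3ccccc3)c(OCc3ccccc3)c(OCc3ccccc3)c1)[C@@H](O)C2=O | intermediate
3 | (2R,3R)-7-(benzyloxy)-3-[(tert-butyldimethylsilyl)oxy]-2-[3,4,5-tris(benzyloxy)phenyl]chroman-4-one | c1ccccc1COc1ccc2c(c1)O[C@H](c1cc(OCc3ccccc3)c(OCc3ccccc3)c(OCc3ccccc3)c1)[C@@H](O[Si](C)(C)C(C)(C)C)C2=O | intermediate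
4 | (2R,3R)-7-(benzyloxy)-2-[2-bromo-3,4,5-tris(benzyloxy)phenyl]-3-[(tert-butyldimethylsilyl)oxy]chroman-4-one | c1ccccc1COc1ccc2c(c1)O[C@H](c1c(Br)c(OCc3ccccc3)c(OCc3ccccc3)c(OCc3ccccc3)c1)[C@@H](O[Si](C)(C)C(C)(C)C)C2=O | intermediate
5 | lithium 4-alkoxide from 4, C4–O cis to the 3-silyloxy group (2,3-trans-3,4-cis) | c1ccccc1COc1ccc2c(c1)O[C@H](c1c(Br)c(OCc3ccccc3)c(OCc3ccccc3)c(OCc3ccccc3)c1)[C@@H](O[Si](C)(C)C(C)(C)C)[C@H]2[O-].[Li+] | intermediate
6 | (2R,3R,4S)-7-(benzyloxy)-2-[2-bromo-3,4,5-tris(benzyloxy)phenyl]-3,4-bis[(tert-butyldimethylsilyl)oxy]chroman (2,3-trans-3,4-cis) | c1ccccc1COc1ccc2c(c1)O[C@H](c1c(Br)c(OCc3ccccc3)c(OCc3ccccc3)c(OCc3ccccc3)c1)[C@@H](O[Si](C)(C)C(C)(C)C)[C@H]2O[Si](C)(C)C(C)(C)C | intermediate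
7 | 4-(benzyloxy)-2-hydroxybenzaldehyde | O=Cc1ccc(OCc2ccccc2)cc1O | starting material
8 | sodium 5-(benzyloxy)-2-formylphenolate | O=Cc1ccc(OCc2ccccc2)cc1[O-].[Na+] | intermediate
9 | aryllithium from 6 (Li in place of Br at C2' of ring E) | c1ccccc1COc1ccc2c(c1)O[C@H](c1c([Li])c(OCc3ccccc3)c(OCc3ccccc3)c(OCc3ccccc3)c1)[C@@H](O[Si](C)(C)C(C)(C)C)[C@H]2O[Si](C)(C)C(C)(C)C | intermediate
10 | [4-(benzyloxy)-2-hydroxyphenyl]{2,3,4-tris(benzyloxy)-6-[(2R,3R,4S)-7-(benzyloxy)-3,4-bis[(tert-butyldimethylsilyl)oxy]chroman-2-yl]phenyl}methanol, both epimers at the carbinol carbon | c1ccccc1COc1ccc2c(c1)O[C@H](c1c(C(O)c4ccc(OCc5ccccc5)cc4O)c(OCc3ccccc3)c(OCc3ccccc3)c(OCc3ccccc3)c1)[C@@H](O[Si](C)(C)C(C)(C)C)[C@H]2O[Si](C)(C)C(C)(C)C | intermediate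
11 | 3,4,5-tris(benzyloxy)benzaldehyde | O=Cc1cc(OCc2ccccc2)c(OCc2ccccc2)c(OCc2ccccc2)c1 | starting material
12 | 3,4,5-tris(benzyloxy)benzonitrile | N#Cc1cc(OCc2ccccc2)c(OCc2ccccc2)c(OCc2ccccc2)c1 | intermediate
13 | N-(bromomagnesio) ketimine of 1-[3,4,5-tris(benzyloxy)phenyl]ethanone | CC(=N[Mg]Br)c1cc(OCc2ccccc2)c(OCc2ccccc2)c(OCc2ccccc2)c1 | intermediate
14 | N-{1-[3,4,5-tris(benzyloxy)phenyl]ethenyl}acetamide | CC(=O)NC(=C)c1cc(OCc2ccccc2)c(OCc2ccccc2)c(OCc2ccccc2)c1 | intermediate
15 | (E)-o-quinone methide from 10, 3-(benzyloxy)-6-(arylmethylidene)cyclohexa-2,4-dien-1-one, aryl = ring E of 10 with its lower unit | c1ccccc1COc1ccc2c(c1)O[C@H](c1c(/C=C4\C=CC(OCc5ccccc5)=CC4=O)c(OCc3ccccc3)c(OCc3ccccc3)c(OCc3ccccc3)c1)[C@@H](O[Si](C)(C)C(C)(C)C)[C@H]2O[Si](C)(C)C(C)(C)C | intermediate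
16 | 2-acetamido-7-(benzyloxy)-2-[3,4,5-tris(benzyloxy)phenyl]-4-arylchroman (N,O-ketal; C4 S, C2 either configuration), aryl as in 17 | c1ccccc1COc1ccc2c(c1)OC(NC(C)=O)(c1cc(OCc3ccccc3)c(OCc3ccccc3)c(OCc3ccccc3)c1)C[C@@H]2c1c([C@H]2Oc3cc(OCc4ccccc4)ccc3[C@H](O[Si](C)(C)C(C)(C)C)[C@@H]2O[Si](C)(C)C(C)(C)C)cc(OCc2ccccc2)c(OCc2ccccc2)c1OCc1ccccc1 | intermediate
17 | (4S)-7-(benzyloxy)-2-[3,4,5-tris(benzyloxy)phenyl]-4-aryl-4H-chromene, aryl = 2,3,4-tris(benzyloxy)-6-[(2R,3R,4S)-7-(benzyloxy)-3,4-bis[(tert-butyldimethylsilyl)oxy]chroman-2-yl]phenyl | c1ccccc1COc1ccc2c(c1)OC(c1cc(OCc3ccccc3)c(OCc3ccccc3)c(OCc3ccccc3)c1)=C[C@@H]2c1c([C@H]2Oc3cc(OCc4ccccc4)ccc3[C@H](O[Si](C)(C)C(C)(C)C)[C@@H]2O[Si](C)(C)C(C)(C)C)cc(OCc2ccccc2)c(OCc2ccccc2)c1OCc1ccccc1 | intermediate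
18 | C3 alkylborane (RBH2) from 17, boron trans to both aryl groups | c1ccccc1COc1ccc2c(c1)O[C@H](c1cc(OCc3ccccc3)c(OCc3ccccc3)c(OCc3ccccc3)c1)[C@@H](B)[C@@H]2c1c([C@H]2Oc3cc(OCc4ccccc4)ccc3[C@H](O[Si](C)(C)C(C)(C)C)[C@@H]2O[Si](C)(C)C(C)(C)C)cc(OCc2ccccc2)c(OCc2ccccc2)c1OCc1ccccc1 | intermediate
19 | (2R,3S,4S)-7-(benzyloxy)-2-[3,4,5-tris(benzyloxy)phenyl]-4-aryl-chroman-3-ol (2,3-trans-3,4-trans), aryl as in 17 | c1ccccc1COc1ccc2c(c1)O[C@H](c1cc(OCc3ccccc3)c(OCc3ccccc3)c(OCc3ccccc3)c1)[C@@H](O)[C@@H]2c1c([C@H]2Oc3cc(OCc4ccccc4)ccc3[C@H](O[Si](C)(C)C(C)(C)C)[C@@H]2O[Si](C)(C)C(C)(C)C)cc(OCc2ccccc2)c(OCc2ccccc2)c1OCc1ccccc1 | intermediate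
20 | octa-O-benzyl ether of the target, upper unit (2R,3S,4S)-4-arylchroman-3-ol, lower unit (2R,3S,4S)-chroman-3,4-diol (2,3-trans-3,4-cis) | c1ccccc1COc1ccc2c(c1)O[C@H](c1cc(OCc3ccccc3)c(OCc3ccccc3)c(OCc3ccccc3)c1)[C@@H](O)[C@@H]2c1c([C@H]2Oc3cc(OCc4ccccc4)ccc3[C@H](O)[C@@H]2O)cc(OCc2ccccc2)c(OCc2ccccc2)c1OCc1ccccc1 | intermediate
21 | robinetinidol-(4α→2')-(2R,3S,4S)-leucorobinetinidin, upper unit 2R,3S,4S, lower unit 2R,3S,4S | Oc1ccc2c(c1)O[C@H](c1cc(O)c(O)c(O)c1)[C@@H](O)[C@@H]2c1c([C@H]2Oc3cc(O)ccc3[C@H](O)[C@@H]2O)cc(O)c(O)c1O | target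

Total number of steps: 11 (steps 6 and 7 make the enamide in a side branch).
Longest linear sequence: 9 steps (1 to 5, then 8 to 11).

Steps most likely to fail

1. Step 8 (key step). Process at risk: the face selection at the methide carbon may be eroded by the two ortho substituents of ring E and by a mismatch with the chiral lower unit, and electron-rich arenes may capture the cation.

2. Step 9. Process at risk: β-elimination of the alkylborane with opening of ring C at O1–C2, or slow hydroboration of the hindered enol ether. Fallback, from 17 back to 19: epoxidation of the enol ether with mCPBA in MeOH–CH2Cl2 buffered with NaHCO3 (attack anti to the C4 aryl group, methanolysis of the epoxide at C2) would give the mixed ketal 2-methoxy-4-arylflavan-3-ol F1. Reduction of this ketal with Et3SiH and catalytic trimethylsilyl trifluoromethanesulfonate in CH2Cl2 at −78 °C, through the C2 oxocarbenium ion with axial hydride delivery as in C-aryl glycoside synthesis, would give 19.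

3. Step 11. Process at risk: hydrogenolysis of the benzylic C4–OH of ring F once O7 of ring D is free. Fallback, from 19 (passing by 20) back to 21: 19 would be hydrogenolysed first (H2, Pd(OH)2/C, EtOAc–THF) with the 4-oxygen still silylated, to give the octaphenol bis-silyl ether F2. The two silyl ethers would then be removed with HF·pyridine buffered with pyridine in THF at 0 °C to give 21.

Further compounds
F1 | step 9 | 2-methoxy ketal of 19, 7-(benzyloxy)-2-methoxy-2-[3,4,5-tris(benzyloxy)phenyl]-4-arylchroman-3-ol (C2 either configuration, 3-OH trans to the C4 aryl group, aryl as in 17) | c1ccccc1COc1ccc2c(c1)OC(OC)(c1cc(OCc3ccccc3)c(OCc3ccccc3)c(OCc3ccccc3)c1)[C@@H](O)[C@@H]2c1c([C@H]2Oc3cc(OCc4ccccc4)ccc3[C@H](O[Si](C)(C)C(C)(C)C)[C@@H]2O[Si](C)(C)C(C)(C)C)cc(OCc2ccccc2)c(OCc2ccccc2)c1OCc1ccccc1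
F2 | step 11 | 3,4-bis-O-(tert-butyldimethylsilyl) ether of the target at the lower unit, all phenols free | Oc1ccc2c(c1)O[C@H](c1cc(O)c(O)c(O)c1)[C@@H](O)[C@@H]2c1c([C@H]2Oc3cc(O)ccc3[C@H](O[Si](C)(C)C(C)(C)C)[C@@H]2O[Si](C)(C)C(C)(C)C)cc(O)c(O)c1O
A1 | direct plan | hexa-O-benzyl-leucorobinetinidin, (2R,3S,4R)-3,4,7-tris(benzyloxy)-2-[3,4,5-tris(benzyloxy)phenyl]chroman | c1ccccc1COc1ccc2c(c1)O[C@H](c1cc(OCc3ccccc3)c(OCc3ccccc3)c(OCc3ccccc3)c1)[C@@H](OCc1ccccc1)[C@@H]2OCc1ccccc1
A2 | direct plan | 3,4,5-tris(benzyloxy)phenol | Oc1cc(OCc2ccccc2)c(OCc2ccccc2)c(OCc2ccccc2)c1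
A3 | direct plan | 4α-arylflavan phenol, 2-{(2R,3S,4S)-3,7-bis(benzyloxy)-2-[3,4,5-tris(benzyloxy)phenyl]chroman-4-yl}-3,4,5-tris(benzyloxy)phenol | c1ccccc1COc1ccc2c(c1)O[C@H](c1cc(OCc3ccccc3)c(OCc3ccccc3)c(OCc3ccccc3)c1)[C@@H](OCc1ccccc1)[C@@H]2c1c(O)cc(OCc3ccccc3)c(OCc3ccccc3)c1OCc1ccccc1
A4 | direct plan | aryl aldehyde, 2-{(2R,3S,4S)-3,7-bis(benzyloxy)-2-[3,4,5-tris(benzyloxy)phenyl]chroman-4-yl}-3,4,5-tris(benzyloxy)benzaldehyde | c1ccccc1COc1ccc2c(c1)O[C@H](c1cc(OCc3ccccc3)c(OCc3ccccc3)c(OCc3ccccc3)c1)[C@@H](OCc1ccccc1)[C@@H]2c1c(C=O)cc(OCc3ccccc3)c(OCc3ccccc3)c1OCc1ccccc1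
A5 | direct plan | (E)-2'-hydroxychalcone from A4, (E)-1-[4-(benzyloxy)-2-hydroxyphenyl]-3-arylprop-2-en-1-one | c1ccccc1COc1ccc2c(c1)O[C@H](c1cc(OCc3ccccc3)c(OCc3ccccc3)c(OCc3ccccc3)c1)[C@@H](OCc1ccccc1)[C@@H]2c1c(/C=C/C(=O)c3ccc(OCc4ccccc4)cc3O)cc(OCc3ccccc3)c(OCc3ccccc3)c1OCc1ccccc1
A6 | direct plan | (2S)-flav-3-ene, (2S)-7-(benzyloxy)-2-aryl-2H-chromene carrying the upper unit | c1ccccc1COc1ccc2c(c1)O[C@H](c1cc(OCc3ccccc3)c(OCc3ccccc3)c(OCc3ccccc3)c1)[C@@H](OCc1ccccc1)[C@@H]2c1c([C@H]3Oc4cc(OCc5ccccc5)ccc4C=C3)cc(OCc3ccccc3)c(OCc3ccccc3)c1OCc1ccccc1
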